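**Retrosynthetic overview**
- All three coumarin ring systems are bought intact as umbelliferone 1, so no ring is formed in the route.
- C8–C8' axis: umbelliferone is iodinated at C8 (2), O-methylated (3) and homocoupled (Ullmann) to the symmetric bicoumarin 4.
- C3–O(aryl) ether, the key disconnection: cut between C3 of one half of 4 and the phenol oxygen of a third umbelliferone. It is made in one pot by C3–H conversion into alkenyl(mesityl)iodonium salt 5 and copper-catalysed O-alkenylation, giving 6.
- Last: double O-demethylation of 6 gives the target 7.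
- Order of bond formation: C8–I, O–Me, C8–C8', C3–O, O–Me cleavage.

Assumption: the SMILES carries no stereocentre and no axial descriptor, so the target is taken as the constitution drawn and the 8,8' axis is formed without control.

**Step 1**
Reactants: 1 umbelliferone (7-hydroxycoumarin)
Product: 2 7-hydroxy-8-iodocoumarin
Conditions: I2 (1.05 equiv), KI, 20% aq. NH3, 0 °C to rt; then dil. HCl
Reagents that add atoms: iodine, II
Why: Electrophilic aromatic iodination of the phenoxide; bond fixation makes C8 (between O7 and the ring oxygen) the most nucleophilic carbon, as at the alpha position of 2-naphthol, and no stereocentre is formed.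

**Step 2**
Reactants: 2 7-hydroxy-8-iodocoumarin
Product: 3 8-iodo-7-methoxycoumarin
Conditions: MeI (1.5 equiv), K2CO3, acetone, reflux
Reagents that add atoms: iodomethane, CI
Why: Williamson ether synthesis on the only nucleophile present; the lactone is inert to K2CO3 in acetone and no stereocentre is formed.

**Step 3**
Reactants: 3 8-iodo-7-methoxycoumarin (two molecules)
Product: 4 7,7'-dimethoxy-8,8'-bicoumarin
Conditions: activated Cu bronze (5 equiv), DMF, 150 °C, N2, 24 h
Reagents that add atoms: none
Why: Classical Ullmann reductive homocoupling, which tolerates an aryl iodide flanked by two oxygen substituents and leaves lactone and methyl ether untouched; the axis is formed without control, as assumed.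

**Step 4**
Reactants: 4 7,7'-dimethoxy-8,8'-bicoumarin; 1 umbelliferone
Product: 6 di-O-methyltriumbelletin (7,7'-dimethoxy-3-[(2-oxo-2H-chromen-7-yl)oxy]-8,8'-bicoumarin), via (bicoumarin-3-yl)(mesityl)iodonium tosylate 5 (not isolated)
Conditions: MesI(OAc)2 (0.7 equiv), TsOH·H2O (0.7 equiv), HFIP, 0 °C to rt, 3 h; evaporate; then 1 (0.8 equiv), Cu(MeCN)4PF6 (10 mol %), K2CO3 (1.5 equiv), CH2Cl2–MeCN 4:1, rt, 12 h; unreacted 4 recovered and recycled
Reagents that add atoms: iodomesitylene diacetate, CC(=O)OI(OC(C)=O)c1c(C)cc(C)cc1C; p-toluenesulfonic acid monohydrate, Cc1ccc(cc1)S(=O)(=O)O.O (both end up only in intermediate 5 and leave again before 6)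
Why: Proposed new method: in HFIP the trivalent iodine electrophile MesI(OH)OTs, made in the flask, attacks C3 of one p-methoxycinnamate-like half of 4 (C8 is blocked and C6, ortho to OMe, is poorly accessible to the bulky reagent); the C4 benzylic cation stabilised by the 7-OMe group loses the acidic C3 proton to give alkenyl(mesityl)iodonium salt 5, the limiting amount of iodane and the positive charge of 5 holding the reaction at one half. Monovalent copper then inserts into the C3–I bond while the hindered mesityl group stays on iodine, the potassium phenoxide of 1 binds the trivalent alkenylcopper, and C–O reductive elimination gives the ipso ether 6, which avoids the conjugate-addition/cine-substitution path open to a free phenoxide; no stereocentre is formed. The closest known reaction types are the dehydrative C–H condensation of Koser-type reagents with electron-rich arenes and uracils in fluoroalcohols and the copper-catalysed O-arylation or O-alkenylation of phenols with diaryl- or alkenyl(aryl)iodonium salts; to my knowledge neither has been applied to the C3–H bond of a coumarin or combined into a C–H aryloxylation of an enoate.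

**Step 5**
Reactants: 6 di-O-methyltriumbelletin
Product: 7 triumbelletin
Conditions: BBr3 (8 equiv), CH2Cl2, −78 °C to rt; then ice-water
Reagents that add atoms: none
Why: Lewis acid-mediated aryl methyl ether cleavage in which bromide attacks only the sp3 methyl carbons, so the C3–O–C7 ether (both carbons sp2) and the three lactones survive; no stereocentre is involved.

**Compound list**
1 | umbelliferone (7-hydroxy-2H-chromen-2-one) | O=c1ccc2ccc(O)cc2o1 | starting material
2 | 7-hydroxy-8-iodo-2H-chromen-2-one | O=c1ccc2ccc(O)c(I)c2o1 | intermediate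
3 | 8-iodo-7-methoxy-2H-chromen-2-one | COc1ccc2ccc(=O)oc2c1I | intermediate
4 | 7,7'-dimethoxy-2H,2'H-[8,8'-bichromene]-2,2'-dione | COc1ccc2ccc(=O)oc2c1-c1c(OC)ccc2ccc(=O)oc12 | intermediate
5 | [7,7'-dimethoxy-2,2'-dioxo-2H,2'H-8,8'-bichromen-3-yl](2,4,6-trimethylphenyl)iodonium 4-methylbenzenesulfonate | COc1ccc2cc([I+]c3c(C)cc(C)cc3C)c(=O)oc2c1-c1c(OC)ccc2ccc(=O)oc12.Cc1ccc(cc1)S(=O)(=O)[O-] | intermediate
6 | 7,7'-dimethoxy-3-[(2-oxo-2H-chromen-7-yl)oxy]-2H,2'H-[8,8'-bichromene]-2,2'-dione | COc1ccc2cc(Oc3ccc4ccc(=O)oc4c3)c(=O)oc2c1-c1c(OC)ccc2ccc(=O)oc12 | intermediate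
7 | triumbelletin, 7,7'-dihydroxy-3-[(2-oxo-2H-chromen-7-yl)oxy]-2H,2'H-[8,8'-bichromene]-2,2'-dione | O=c1ccc2ccc(Oc3cc4ccc(O)c(-c5c(O)ccc6ccc(=O)oc56)c4oc3=O)cc2o1 | target

**Step count**
Total: 5 steps. Longest linear sequence: 5 steps (1 → 2 → 3 → 4 → 6 → 7).

**Three steps most likely to fail**

1. Step 4 (the new C3–H aryloxylation). The iodane may attack C6 instead of C3, both halves may react, or the phenoxide may add at C4 and give the 4-aryloxy isomer. The fallback uses known reactions only, sets out from 4 and comes back at 6. Compound 4 is brominated once at C3 with NBS (0.7 equiv) in MeCN, the usual site of halogenation of 7-alkoxycoumarins, to give 3-bromo-7,7'-dimethoxy-8,8'-bicoumarin F1. F1 is then joined to umbelliferone 1 by a palladium-catalysed C–O cross-coupling of the Buchwald diaryl ether type (Pd2(dba)3, tBuXPhos, K3PO4, toluene, 100 °C), where oxidative addition of zerovalent palladium to the C3–Br bond fixes the ipso position, to give 6.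

2. Step 3 (Ullmann homocoupling). The iodide is doubly ortho-substituted, and hydrodeiodination to 7-methoxycoumarin can outrun coupling at 150 °C. The fallback sets out from 3 and comes back at 4. Half of 3 is converted by Miyaura borylation (B2pin2, PdCl2(dppf), KOAc, dioxane, 90 °C) into 7-methoxy-8-(4,4,5,5-tetramethyl-1,3,2-dioxaborolan-2-yl)coumarin F2. F2 is then cross-coupled with the other half of 3 in a Suzuki–Miyaura reaction using a ligand made for tetra-ortho-substituted biaryls (Pd(OAc)2, SPhos, anhydrous K3PO4, toluene, 100 °C) to give 4.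

3. Step 5 (double demethylation). The two ethers sit next to the biaryl axis, and the excess BBr3 needed may degrade the tris-lactone. The fallback changes the protecting group, sets out from 2 and comes back at 7. Compound 2 is alkylated with 2-bromopropane (K2CO3, DMF, 60 °C) to 8-iodo-7-isopropoxycoumarin F3, which is homocoupled as in step 3 (Cu bronze, DMF, 150 °C) to 7,7'-diisopropoxy-8,8'-bicoumarin F4. F4 is taken through the one-pot sequence of step 4 with 1, by way of the corresponding (bicoumarin-3-yl)(mesityl)iodonium tosylate F5 (not isolated), to 7,7'-diisopropoxy-3-[(2-oxo-2H-chromen-7-yl)oxy]-8,8'-bicoumarin F6. The isopropyl ethers of F6 are then cleaved under much milder conditions (BCl3, CH2Cl2, −20 to 0 °C) to give 7.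

**Further compounds**
F1 | step 4 | 3-bromo-7,7'-dimethoxy-2H,2'H-[8,8'-bichromene]-2,2'-dione | COc1ccc2cc(Br)c(=O)oc2c1-c1c(OC)ccc2ccc(=O)oc12
F2 | step 3 | 7-methoxy-8-(4,4,5,5-tetramethyl-1,3,2-dioxaborolan-2-yl)-2H-chromen-2-one | COc1ccc2ccc(=O)oc2c1B1OC(C)(C)C(C)(C)O1
F3 | step 5 | 8-iodo-7-(propan-2-yloxy)-2H-chromen-2-one | CC(C)Oc1ccc2ccc(=O)oc2c1I
F4 | step 5 | 7,7'-bis(propan-2-yloxy)-2H,2'H-[8,8'-bichromene]-2,2'-dione | CC(C)Oc1ccc2ccc(=O)oc2c1-c1c(OC(C)C)ccc2ccc(=O)oc12
F5 | step 5 | [2,2'-dioxo-7,7'-bis(propan-2-yloxy)-2H,2'H-8,8'-bichromen-3-yl](2,4,6-trimethylphenyl)iodonium 4-methylbenzenesulfonate | CC(C)Oc1ccc2cc([I+]c3c(C)cc(C)cc3C)c(=O)oc2c1-c1c(OC(C)C)ccc2ccc(=O)oc12.Cc1ccc(cc1)S(=O)(=O)[O-]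
F6 | step 5 | 3-[(2-oxo-2H-chromen-7-yl)oxy]-7,7'-bis(propan-2-yloxy)-2H,2'H-[8,8'-bichromene]-2,2'-dione | CC(C)Oc1ccc2cc(Oc3ccc4ccc(=O)oc4c3)c(=O)oc2c1-c1c(OC(C)C)ccc2ccc(=O)oc12
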